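**Retrosynthetic overview**
1. The C6'–CH2–CH2–C9 linker is cut at Ca–Cb: a vinylogous Mukaiyama aldol between the γ-methyl of the left enone (27) and the C9-aldehyde of the right fragment (15), then dehydration and hydrogenation.
2. Left fragment (cis-decalone with C1'-carbinol): from (R)-carvone. The key step is a Claisen [3,3] rearrangement of a carvone-derived tertiary α-ketol, which forges C5'–C4'(Me2) and regenerates the enone. Ring 2 then closes by a Prins cyclisation, and C1'(Me)OH comes from HAT hydration of an exocyclic methylene.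
3. Right fragment (trans-oxepane–ring B): from (S)-carvone. C10 is made by double α'-alkylation, C5–O by Baeyer–Villiger, the oxepane by 7-endo epoxy-alcohol opening, C8–OH by enolate hydroxylation, and C9–CH2 by methylenation/hydroboration.
4. Ring order: ring 1 (carvone) → ring 2 (Prins) on the left; ring B (carvone) → oxepane on the right; the two halves are joined last.

Assumptions, one line each:
- Alkylation at C6 of carvone is anti to the C5 isopropenyl.
- The cis-fused decalin is the thermodynamic sink at C5'.
- Hydride reduction of oxepan-3-one 10 delivers the required C3 epimer; the minor epimer is recycled through Step 8.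

**Step 1**
Reactants: 1 (S)-carvone
Product: 2 trans-6-methylcarvone
Conditions: LDA, THF, –78 °C; then MeI, –78 → 0 °C
Reagents that add atoms: methyl iodide, CI
Why: Kinetic C6 (α') enolate alkylation; the new C6 centre is anti to the C5 isopropenyl (axial attack), and C5 comes from the chiral pool.

**Step 2**
Reactants: 2; 3 5-iodo-2-methylpent-2-ene
Product: 4 6-methyl-6-(4-methylpent-3-enyl)carvone (Me cis, chain trans to isopropenyl)
Conditions: LDA, THF, –78 °C; then 3, DMPU, –78 → 0 °C
Reagents that add atoms: none (3 is the reactant)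
Why: Second enolate alkylation, again anti to the C5 substituent, creates the C10 quaternary centre (chain "up", Me "down") by substrate control.

**Step 3**
Reactants: 4
Product: 5 3,4-epoxide of the homoprenyl alkene (≈1:1 at the epoxide C3)
Conditions: mCPBA (1.0 equiv), NaHCO3, CH2Cl2, –20 °C
Reagents that add atoms: mCPBA, OOC(=O)c1cccc(Cl)c1
Why: Prilezhaev epoxidation is selective for the electron-rich trisubstituted alkene over the isopropenyl and enone; the epoxide epimers converge at Step 8.

**Step 4**
Reactants: 5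
Product: 6 5-acetyl analogue (methyl ketone)
Conditions: O3, CH2Cl2/MeOH, –78 °C; then PPh3
Reagents that add atoms: ozone, [O-][O+]=O
Why: Ozonolysis of the most electron-rich remaining alkene (isopropenyl); the epoxide and enone survive; C5 is untouched.

**Step 5**
Reactants: 6
Product: 7 C5 acetate
Conditions: mCPBA, NaHCO3, CH2Cl2, 25 °C
Reagents that add atoms: mCPBA, OOC(=O)c1cccc(Cl)c1
Why: Baeyer–Villiger oxidation; the secondary ring carbon migrates with retention, fixing C5–O with the carvone configuration.

**Step 6**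
Reactants: 7
Product: 8 C5 alcohol
Conditions: K2CO3, MeOH, 25 °C
Reagents that add atoms: none
Why: Mild methanolysis of the acetate leaves the epoxide, enone and all stereocentres intact.

**Step 7**
Reactants: 8
Product: 9 trans-fused oxepane enone (C3-OH epimer mixture)
Conditions: CSA (10 mol %), CH2Cl2, 0 °C
Reagents that add atoms: none
Why: Acid-promoted epoxy-alcohol opening; C5–OH attacks the tertiary epoxide carbon (7-endo, Markovnikov), forming the trans-diequatorial oxepane with C3 retained as epimers.

**Step 8**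
Reactants: 9
Product: 10 oxepan-3-one
Conditions: Dess–Martin periodinane, NaHCO3, CH2Cl2, 25 °C
Reagents that add atoms: none
Why: Oxidation collapses both C3 epimers to one ketone, so C3 can be set by ring control in Step 9.

**Step 9**
Reactants: 10
Product: 11 C3-hydroxy, 8α-hydroxy, 9-oxo compound
Conditions: L-Selectride (2.5 equiv), THF, –78 °C; then Davis oxaziridine, –78 → –40 °C
Reagents that add atoms: 2-(phenylsulfonyl)-3-phenyloxaziridine, O=S(=O)(c1ccccc1)N1OC1c1ccccc1
Why: Hydride reduces the C3 ketone from the less hindered face of the fused ring and adds 1,4 to the enone to give the C8/C9 enolate. The enolate is hydroxylated from the α face because the β face is blocked by the axial C10–Me, giving 8α-OH/8β-Me.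

**Step 10**
Reactants: 11
Product: 12 bis-TES ether (C3-OTES, C8-OTES)
Conditions: TESOTf (3 equiv), 2,6-lutidine, CH2Cl2, –78 → 0 °C
Reagents that add atoms: triethylsilyl triflate, CC[Si](CC)(CC)OS(=O)(=O)C(F)(F)F
Why: Protects the OH groups before methylenation and oxidation; C8 and C10 have no enolisable H, so the ketone is untouched.

**Step 11**
Reactants: 12
Product: 13 9-methylene compound
Conditions: Tebbe reagent (3 equiv), pyridine, THF/toluene, –40 → 25 °C
Reagents that add atoms: Tebbe reagent as CH2 source, C=[Ti](C1C=CC=C1)C1C=CC=C1.C[Al](C)Cl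
Why: Titanium methylenation works on the very hindered, non-enolisable C9 ketone.

**Step 12**
Reactants: 13
Product: 14 C9–CH2OH (9α-H)
Conditions: 9-BBN, THF, 25 °C; then H2O2, NaOH (aq), 0 → 25 °C
Reagents that add atoms: hydrogen peroxide, OO
Why: Hydroboration of the exocyclic alkene is syn and from the α face (β face shielded by 1,3-diaxial methyls), giving the 9α-H/equatorial CH2OH of the target.

**Step 13**
Reactants: 14
Product: 15 right-hand aldehyde (C9–CHO)
Conditions: Dess–Martin periodinane, NaHCO3, CH2Cl2, 25 °C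
Reagents that add atoms: none
Why: Mild oxidation; any epimerisation at C9 favours the equatorial CHO, which is the target configuration.

**Step 14**
Reactants: 16 (R)-carvone
Product: 17 TMS enol ether of 3-methyl-dihydrocarvone (C3 epimer irrelevant)
Conditions: Me2CuLi, TMSCl, Et2O, –78 °C
Reagents that add atoms: lithium dimethylcuprate, C[Cu-]C.[Li+]; trimethylsilyl chloride, C[Si](C)(C)Cl
Why: Cuprate 1,4-addition of methyl (this carbon becomes Ca) with enolate trapping; C5 (future C10') is the chiral-pool centre.

**Step 15**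
Reactants: 17
Product: 18 (R)-2,3-dimethyl-5-isopropenylcyclohex-2-enone
Conditions: Pd(OAc)2 (1.1 equiv), MeCN, 25 °C
Reagents that add atoms: none
Why: Saegusa–Ito oxidation regenerates the enone and removes the C3 stereocentre, leaving the β-methyl (Ca) enone.

**Step 16**
Reactants: 18
Product: 19 endocyclic TMS dienol ether
Conditions: TMSOTf, Et3N, CH2Cl2, 0 °C
Reagents that add atoms: trimethylsilyl triflate, C[Si](C)(C)OS(=O)(=O)C(F)(F)F
Why: Thermodynamic γ-deprotonation at C5' (the ring CH2) gives the conjugated 1-silyloxy-cyclohexadiene.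

**Step 17**
Reactants: 19
Product: 20 α-ketol (2-hydroxy-2,3-dimethyl-5-isopropenylcyclohex-3-en-1-one; OH anti to isopropenyl)
Conditions: DMDO (acetone), –78 → 0 °C; then 1 M HCl, THF
Reagents that add atoms: dimethyldioxirane, CC1(C)OO1
Why: Rubottom oxidation; DMDO attacks the electron-rich silyl enol ether from the face anti to the C10' isopropenyl, the silyl group migrates to the new tertiary alkoxide, and acid removes it.

**Step 18 (key step)**
Reactants: 20; 21 1,1-dimethoxy-2-methylpropane
Product: 22 aldehyde with C4'Me2–CHO on C5' and enone C8'(=O)–C7'(Me)=C6'(Me)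
Conditions: PPTS (10 mol %), toluene, 110 °C, MeOH removed (Dean–Stark)
Reagents that add atoms: none (21 is the reactant)
Why: Büchi–Wüest/Claisen [3,3] rearrangement of the in-situ allyl isobutenyl ether; chair TS, suprafacial on the face of the C7'–O bond, builds the quaternary C4'–tertiary C5' bond and regenerates the enone (C5' epimerised later).

**Step 19**
Reactants: 22
Product: 23 ring-2 alcohol with C3'-OH and exocyclic C1'=CH2 (C3' epimer mixture)
Conditions: Me2AlCl (1.5 equiv), CH2Cl2, –78 → 0 °C
Reagents that add atoms: none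
Why: Intramolecular carbonyl-ene (Prins) cyclisation of the isopropenyl onto the non-enolisable aldehyde closes ring 2 (6-endo) via the tertiary cation, giving the exocyclic methylene.

**Step 20**
Reactants: 23
Product: 24 O-phenyl thionocarbonate
Conditions: PhOC(S)Cl, DMAP, pyridine, CH2Cl2, 25 °C
Reagents that add atoms: phenyl chlorothionoformate, S=C(Cl)Oc1ccccc1
Why: Activates the C3' alcohol for radical deoxygenation; its stereochemistry is irrelevant.

**Step 21**
Reactants: 24
Product: 25 trans-fused methylene decalone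
Conditions: Bu3SnH, AIBN, toluene, 110 °C
Reagents that add atoms: none
Why: Barton–McCombie deoxygenation turns C3' into CH2.

**Step 22**
Reactants: 25
Product: 26 cis-fused methylene decalone
Conditions: t-BuOK, t-BuOH, 80 °C
Reagents that add atoms: none
Why: C5' is the γ-carbon of the enone, so thermodynamic dienolate epimerisation moves the bulky C4'Me2 pseudo-axial to relieve A(1,2) strain with the C6' substituent, giving the cis ring fusion.

**Step 23**
Reactants: 26
Product: 27 left fragment (C1'(Me)OH)
Conditions: Co(acac)2 (10 mol %), PhSiH3, O2 (1 atm), i-PrOH, 25 °C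
Reagents that add atoms: dioxygen, O=O
Why: Mukaiyama HAT hydration of the exocyclic methylene gives the tertiary radical at C1', trapped by O2 on the convex face (ring 1 shields the other face), so OH is on the same side as the fusion H atoms and Me on the concave side, as in the target.

**Step 24**
Reactants: 27; 15
Product: 28 aldol adduct (Cb-OH, C1'-OTES; Cb epimer mixture)
Conditions: TESOTf, Et3N, CH2Cl2, 0 °C (tertiary OTES plus exocyclic dienol TES ether); then 15, BF3·OEt2, –78 °C; NaHCO3 work-up
Reagents that add atoms: triethylsilyl triflate, CC[Si](CC)(CC)OS(=O)(=O)C(F)(F)F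
Why: Vinylogous Mukaiyama aldol at the exocyclic γ-carbon; the endocyclic dienolate is disfavoured by strain, so only Ca–Cb forms.

**Step 25**
Reactants: 28
Product: 29 (E)-dienone (C6'–CaH=CbH–C9)
Conditions: MsCl, Et3N, CH2Cl2, 0 °C; then DBU, 25 °C
Reagents that add atoms: none
Why: Mesylation followed by vinylogous E1cB elimination removes the Cb stereocentre.

**Step 26**
Reactants: 29
Product: 30 fully protected target
Conditions: H2 (1 atm), 10% Pd/C, EtOAc, 25 °C
Reagents that add atoms: none
Why: The unhindered disubstituted γ,δ-alkene is reduced selectively; the tetrasubstituted enone alkene survives.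

**Step 27**
Reactants: 30
Product: 31 target
Conditions: HF·pyridine, THF, 25 → 40 °C
Reagents that add atoms: none
Why: Global removal of the three TES ethers; no stereocentre is touched.

**Compound list**
1 | (S)-(+)-carvone | C=C(C)[C@H]1CC=C(C)C(=O)C1 | starting material
2 | trans-6-methylcarvone | C=C(C)[C@H]1CC=C(C)C(=O)[C@@H]1C | intermediate
3 | 5-iodo-2-methylpent-2-ene | CC(C)=CCCI | starting material
4 | 6-Me-6-(4-methylpent-3-enyl)carvone | C=C(C)[C@H]1CC=C(C)C(=O)[C@]1(C)CCC=C(C)C | intermediate
5 | 3,4-epoxide of 4 (epoxide-C3 epimer mixture) | C=C(C)[C@H]1CC=C(C)C(=O)[C@]1(C)CCC2OC2(C)C | intermediate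
6 | methyl ketone from 5 | CC(=O)[C@H]1CC=C(C)C(=O)[C@]1(C)CCC2OC2(C)C | intermediate
7 | C5 acetate | CC(=O)O[C@H]1CC=C(C)C(=O)[C@]1(C)CCC2OC2(C)C | intermediate
8 | C5 alcohol | O[C@H]1CC=C(C)C(=O)[C@]1(C)CCC2OC2(C)C | intermediate
9 | oxepane enone, C3-OH epimer mixture | CC1=CC[C@@H]2OC(C)(C)C(O)CC[C@@]2(C)C1=O | intermediate
10 | oxepan-3-one enone | CC1=CC[C@@H]2OC(C)(C)C(=O)CC[C@@]2(C)C1=O | intermediate
11 | 3-hydroxy-8α-hydroxy-9-ketone | C[C@]1(O)CC[C@@H]2OC(C)(C)[C@@H](O)CC[C@@]2(C)C1=O | intermediate
12 | bis-TES ether of 11 | C[C@]1(O[Si](CC)(CC)CC)CC[C@@H]2OC(C)(C)[C@@H](O[Si](CC)(CC)CC)CC[C@@]2(C)C1=O | intermediate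
13 | 9-methylene compound | C[C@]1(O[Si](CC)(CC)CC)CC[C@@H]2OC(C)(C)[C@@H](O[Si](CC)(CC)CC)CC[C@@]2(C)C1=C | intermediate
14 | C9–CH2OH compound | C[C@]1(O[Si](CC)(CC)CC)CC[C@@H]2OC(C)(C)[C@@H](O[Si](CC)(CC)CC)CC[C@@]2(C)[C@@H]1CO | intermediate
15 | right-hand aldehyde | C[C@]1(O[Si](CC)(CC)CC)CC[C@@H]2OC(C)(C)[C@@H](O[Si](CC)(CC)CC)CC[C@@]2(C)[C@@H]1C=O | intermediate
16 | (R)-(–)-carvone | C=C(C)[C@@H]1CC=C(C)C(=O)C1 | starting material
17 | TMS enol ether of 3-methyl-dihydrocarvone (C3 unspecified) | C=C(C)[C@@H]1CC(C)C(C)=C(O[Si](C)(C)C)C1 | intermediate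
18 | 2,3-dimethyl-5-isopropenylcyclohex-2-enone | C=C(C)[C@@H]1CC(C)=C(C)C(=O)C1 | intermediate
19 | TMS dienol ether | C=C(C)[C@@H]1C=C(C)C(C)=C(O[Si](C)(C)C)C1 | intermediate
20 | α-ketol | C=C(C)[C@@H]1C=C(C)[C@@](C)(O)C(=O)C1 | intermediate
21 | 1,1-dimethoxy-2-methylpropane | COC(OC)C(C)C | starting material
22 | Claisen aldehyde | C=C(C)[C@H]1CC(=O)C(C)=C(C)[C@@H]1C(C)(C)C=O | intermediate
23 | Prins alcohol, trans-fused (C3' unspecified) | C=C1CC(O)C(C)(C)[C@H]2C(C)=C(C)C(=O)C[C@H]12 | intermediate
24 | thionocarbonate | C=C1CC(OC(=S)Oc3ccccc3)C(C)(C)[C@H]2C(C)=C(C)C(=O)C[C@H]12 | intermediate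
25 | trans-fused methylene decalone | C=C1CCC(C)(C)[C@H]2C(C)=C(C)C(=O)C[C@H]12 | intermediate
26 | cis-fused methylene decalone | C=C1CCC(C)(C)[C@@H]2C(C)=C(C)C(=O)C[C@H]12 | intermediate
27 | left fragment | C[C@]1(O)CCC(C)(C)[C@@H]2C(C)=C(C)C(=O)C[C@H]12 | intermediate
28 | aldol adduct (Cb unspecified) | CC1=C(CC(O)[C@H]2[C@]3(C)CC[C@H](O[Si](CC)(CC)CC)C(C)(C)O[C@H]3CC[C@]2(C)O[Si](CC)(CC)CC)[C@@H]2[C@H](CC1=O)[C@@](C)(O[Si](CC)(CC)CC)CCC2(C)C | intermediate
29 | dienone | CC1=C(C=C[C@H]2[C@]3(C)CC[C@H](O[Si](CC)(CC)CC)C(C)(C)O[C@H]3CC[C@]2(C)O[Si](CC)(CC)CC)[C@@H]2[C@H](CC1=O)[C@@](C)(O[Si](CC)(CC)CC)CCC2(C)C | intermediate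
30 | tris-TES target | CC1=C(CC[C@H]2[C@]3(C)CC[C@H](O[Si](CC)(CC)CC)C(C)(C)O[C@H]3CC[C@]2(C)O[Si](CC)(CC)CC)[C@@H]2[C@H](CC1=O)[C@@](C)(O[Si](CC)(CC)CC)CCC2(C)C | intermediate
31 | target | CC1=C(CC[C@H]2[C@]3(C)CC[C@H](O)C(C)(C)O[C@H]3CC[C@]2(C)O)[C@@H]2[C@H](CC1=O)[C@@](C)(O)CCC2(C)C | target

**Total step count:** 27.
**Longest linear sequence:** 17 steps (Steps 1–13, then 24–27).

**Three steps most likely to fail**
1. **Step 7 (7-endo epoxy-alcohol cyclisation).** The 6-exo THP could compete.
 Fallback: carry the alkene (no epoxide) and close the ring by NIS 7-endo iodoetherification of the C5–OH onto the alkene. Then convert the C3-iodide to C3-OH through a transient epoxide, or set C3 by oxidation/reduction.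
2. **Step 18 (Claisen on the tertiary α-ketol).** Ketal formation or failed mixed-acetal formation is possible.
 Fallback: abandon the Claisen and build C5'–C4' by Mukaiyama–Michael addition of the carvone kinetic silyl enol ether to prenal, Wittig methylenation, RCM onto the isopropenyl, and Mukaiyama hydration. The chain is then installed by MeLi 1,2-addition and oxidative transposition.
3. **Step 24 (vinylogous aldol with the neopentyl aldehyde).** It is hindered and regioselectivity is uncertain.
 Fallback: make the 3-vinyl enone (vinyl cuprate in Step 14) and the C9-vinyl compound (Wittig methylenation of 15), join them by cross-metathesis (Hoveyda–Grubbs II), then hydrogenate.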